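The spiro carbon (C1) carries a tertiary carbinol (C6, methyl and OH) in the six-membered ring and a CHOH carbon (C7) in the five-membered ring, the pattern of a β-hydroxy ketone. The cyclopentane is therefore not cyclised but grown from a cyclobutane: a Lewis-acid semipinacol rearrangement of a 1-(1,2-epoxycyclohexyl)cyclobutanol makes the C1–C10 bond, the quaternary spiro centre, the C7 ketone and the anti C6 alcohol in one operation. The precursor is assembled from (S)-carvone, which supplies the six-membered ring, its methyl and the three enal carbons, and cyclobutanone; the triene side chain is added afterwards at C8.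

Key step: step 13

Remark on locants: from compound 20 on, C1 is the spiro carbon; the six-membered ring is C1, C2 (CH with the three-carbon chain), C3 (isopropenyl carbon, later the exocyclic alkene), C4, C5, C6 (C(CH3)OH); the five-membered ring is C1, C7 (C=O, later CHOH), C8 (later the side-chain carbon), C9, C10. Compounds 8–19 keep carvone numbering (C1 carbonyl carbon, C2 methyl-bearing carbon, C5 isopropenyl carbon, C6 allylated carbon).
Assumption: (E)-pent-2-en-4-yn-1-ol, (S)-carvone and cyclobutanone are taken as commercial materials.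

Step 1
Reactants: 1 (E)-pent-2-en-4-yn-1-ol
Product: 3 (2E,4E)-4,8-dimethylnona-2,4,7-trien-1-ol, via dienylalane 2 (not isolated)
Conditions: Me3Al, Cp2ZrCl2 (cat.), CH2Cl2, 0 to 25 °C; then prenyl bromide, Pd(PPh3)4 (cat.), THF, 25 °C
Reagents that add atoms: trimethylaluminium C[Al](C)C; prenyl bromide CC(C)=CCBr
Why: Negishi zirconium-catalysed syn-carboalumination puts methyl and aluminium cis on the terminal alkyne (E trisubstituted alkene), and the alkenylalane then couples with the allylic bromide at its unsubstituted terminus under zerovalent palladium catalysis with retention.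

Step 2
Reactants: 3 (2E,4E)-4,8-dimethylnona-2,4,7-trien-1-ol
Product: 4 (2E,4E)-4,8-dimethylnona-2,4,7-trienal
Conditions: MnO2, CH2Cl2, 25 °C
Reagents that add atoms: none
Why: Allylic oxidation with MnO2 converts the dienylic alcohol into the aldehyde without touching the skipped prenyl alkene.

Step 3
Reactants: 4 (2E,4E)-4,8-dimethylnona-2,4,7-trienal
Product: 5 ethyl (2Z,4E,6E)-2-bromo-6,10-dimethylundeca-2,4,6,9-tetraenoate
Conditions: Ph3P=CHCO2Et, N-bromosuccinimide, CH2Cl2, −20 °C; then 4, 25 °C
Reagents that add atoms: ethyl (triphenylphosphoranylidene)acetate CCOC(=O)C=P(c1ccccc1)(c1ccccc1)c1ccccc1; N-bromosuccinimide O=C1CCC(=O)N1Br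
Why: Wittig olefination with the stabilised bromo ylide formed in the flask should place the ester trans to the chain, so that bromine is cis to C4 (2Z).

Step 4
Reactants: 5 ethyl (2Z,4E,6E)-2-bromo-6,10-dimethylundeca-2,4,6,9-tetraenoate
Product: 6 (2Z,4E,6E)-2-bromo-6,10-dimethylundeca-2,4,6,9-tetraen-1-ol
Conditions: i-Bu2AlH, CH2Cl2, −78 °C
Reagents that add atoms: none
Why: 1,2-Reduction of the enoate by the aluminium hydride at low temperature leaves the alkenyl bromide and the polyene untouched.

Step 5
Reactants: 6 (2Z,4E,6E)-2-bromo-6,10-dimethylundeca-2,4,6,9-tetraen-1-ol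
Product: 7 tert-butyl{[(2Z,4E,6E)-2-bromo-6,10-dimethylundeca-2,4,6,9-tetraen-1-yl]oxy}dimethylsilane
Conditions: t-BuMe2SiCl, imidazole, DMF, 0 °C
Reagents that add atoms: tert-butyldimethylsilyl chloride CC(C)(C)[Si](C)(C)Cl
Why: Silylation of the primary allylic alcohol gives an ether that tolerates the amide base of the later coupling.

Step 6
Reactants: 8 (S)-carvone
Product: 9 (5S,6R)-6-allylcarvone (allyl trans to isopropenyl)
Conditions: LiN(i-Pr)2, THF, −78 °C; then allyl bromide, −78 to 0 °C
Reagents that add atoms: allyl bromide C=CCBr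
Why: Kinetic deprotonation at C6 gives the cross-conjugated dienolate, which is allylated anti to the neighbouring isopropenyl group (enolate alkylation), setting the C6 stereocentre trans to C5.

Step 7
Reactants: 9 (5S,6R)-6-allylcarvone
Product: 11 (5S,6R)-6-allyl-2-methyl-5-(prop-1-en-2-yl)cyclohex-1-en-1-yl trifluoromethanesulfonate, via lithium enolate 10 (not isolated)
Conditions: LiBH(s-Bu)3, THF, −78 °C; then PhNTf2, −78 to 25 °C
Reagents that add atoms: N-phenylbis(trifluoromethanesulfonimide) O=S(=O)(N(c1ccccc1)S(=O)(=O)C(F)(F)F)C(F)(F)F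
Why: Conjugate reduction of the enone gives the tetrasubstituted enolate regiospecifically and O-sulfonylation traps it (reductive enolate trapping), so C6 is never enolised.

Step 8
Reactants: 11 enol triflate
Product: 12 [(5S,6R)-6-allyl-2-methyl-5-(prop-1-en-2-yl)cyclohex-1-en-1-yl]trimethylstannane
Conditions: Me3SnSnMe3, Pd(PPh3)4 (cat.), LiCl, THF, 65 °C
Reagents that add atoms: hexamethylditin C[Sn](C)(C)[Sn](C)(C)C
Why: Palladium-catalysed stannylation of an enol triflate with a distannane (Stille-type coupling) proceeds with retention at the alkene and tolerates the two isolated alkenes.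

Step 9
Reactants: 12 alkenylstannane; 13 cyclobutanone
Product: 15 1-[(5S,6R)-6-allyl-2-methyl-5-(prop-1-en-2-yl)cyclohex-1-en-1-yl]cyclobutan-1-ol, via alkenyllithium 14 (not isolated)
Conditions: MeLi, THF, −78 to −20 °C; then cyclobutanone, −78 °C
Reagents that add atoms: none
Why: Tin–lithium exchange gives the alkenyllithium, which undergoes 1,2-addition to the strained and therefore electrophilic cyclobutanone.

Step 10
Reactants: 15 1-alkenylcyclobutanol
Product: 17 1-[(5S,6R)-6-(3-hydroxypropyl)-2-methyl-5-(prop-1-en-2-yl)cyclohex-1-en-1-yl]cyclobutan-1-ol, via pinacol boronate 16 (not isolated)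
Conditions: pinacolborane, [Ir(cod)Cl]2 (cat.), dppm, CH2Cl2, 25 °C; then NaOH, H2O2, THF/H2O, 0 °C
Reagents that add atoms: pinacolborane CC1(C)OBOC1(C)C (boron of 16); hydrogen peroxide OO (oxygen of 17)
Why: Iridium-catalysed anti-Markovnikov hydroboration selects the monosubstituted alkene over the 1,1-disubstituted and tetrasubstituted ones, and alkaline peroxide oxidation gives the primary alcohol.

Step 11
Reactants: 17 diol
Product: 18 3-[(1R,6S)-2-(1-hydroxycyclobutyl)-3-methyl-6-(prop-1-en-2-yl)cyclohex-2-en-1-yl]propyl decanoate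
Conditions: n-C9H19COCl, pyridine, CH2Cl2, 0 °C
Reagents that add atoms: decanoyl chloride CCCCCCCCCC(Cl)=O
Why: Acylation takes the primary alcohol and leaves the hindered tertiary cyclobutanol free.

Step 12
Reactants: 18 decanoate
Product: 19 epoxy alcohol (epoxide on the former C1=C2 alkene, oxygen cis to the C6 chain and trans to the C5 isopropenyl group)
Conditions: VO(acac)2 (cat.), t-BuOOH, CH2Cl2, 0 °C
Reagents that add atoms: tert-butyl hydroperoxide CC(C)(C)OO
Why: Vanadium-catalysed hydroxyl-directed epoxidation touches only the allylic tetrasubstituted alkene; A(1,2) strain holds the C6 chain pseudoaxial and the C5 isopropenyl axial, the carbinol rotamer that keeps the cyclobutane CH2 away from the chain places the vanadium-bound oxygen on the chain face, and the axial isopropenyl shields the other face, so oxygen should arrive cis to the chain.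

Step 13
Reactants: 19 epoxy alcohol
Product: 20 spiro β-hydroxy ketone (C7 ketone, C6 tertiary alcohol with OH anti to C10 and syn to the C2 chain, C3 isopropenyl trans to the C2 chain)
Conditions: BF3·OEt2, CH2Cl2, −78 °C
Reagents that add atoms: none
Why: BF3 binds the epoxide oxygen, the C–O bond at the epoxide carbon that carries the 1-hydroxycyclobutyl group ionises while the anti-periplanar cyclobutane C–C bond migrates to it and the carbinol oxygen becomes the ketone, a type 3 semipinacol rearrangement (2,3-epoxy alcohol to β-hydroxy ketone) well known for epoxy cyclobutanols. No ring is closed by attack of a nucleophile on a chain: the four-membered ring grows to the cyclopentanone by a 1,2-alkyl shift driven by release of cyclobutane strain, and the same shift creates the spiro quaternary carbon. That carbon is formed with inversion, the migrating CH2 entering anti to the departing oxygen, so its configuration follows from the epoxide face set in step 12. The tertiary carbinol keeps its configuration because its C–O bond is not broken, which gives the required trans relation of the hydroxyl and the migrated CH2 (C10). The step needs cleavage of the C–O bond next to the carbinol and not of the one at the methyl-bearing carbon, and the electron push of the hydroxyl together with the strain release secures this; the two cyclobutane CH2 groups are equivalent, so no question of migratory aptitude arises.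

Step 14
Reactants: 20 spiro β-hydroxy ketone
Product: 21 C6 triethylsilyl ether of 20
Conditions: Et3SiOTf, 2,6-lutidine, CH2Cl2, −78 to 0 °C
Reagents that add atoms: triethylsilyl trifluoromethanesulfonate CC[Si](CC)(CC)OS(=O)(=O)C(F)(F)F
Why: Silylation of the tertiary aldol hydroxyl blocks retro-aldol cleavage of the C1–C6 bond in the later basic step.

Step 15
Reactants: 21 silyl ether
Product: 23 2-substituted acrolein (C3 bears C(=CH2)CHO), via allylic alcohol 22 (not isolated)
Conditions: SeO2 (cat.), t-BuOOH, CH2Cl2, 25 °C; then Dess–Martin periodinane, NaHCO3, CH2Cl2, 0 °C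
Reagents that add atoms: tert-butyl hydroperoxide CC(C)(C)OO
Why: Selenium-mediated allylic oxidation (ene reaction then 2,3-sigmatropic shift) of the 1,1-disubstituted alkene occurs at its methyl group, and the Dess–Martin oxidation brings alcohol and any aldehyde already formed to the same enal.

Step 16
Reactants: 23 2-substituted acrolein
Product: 24 (Z)-tetrasubstituted enal (C3=C(CH3)CHO with CHO syn to C2)
Conditions: RuHCl(CO)(PPh3)3 (cat.), toluene, 80 °C
Reagents that add atoms: none
Why: Ruthenium hydride addition and β-hydride elimination (alkene isomerisation) should move the double bond to the tetrasubstituted, still conjugated position; the substrate does not fix the geometry, so the (Z)-isomer is isolated and the (E)-isomer returned to the same conditions.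

Step 17
Reactants: 24 (Z)-enal
Product: 25 1,3-dioxolane of 24
Conditions: Me3SiOCH2CH2OSiMe3, Me3SiOTf (cat.), CH2Cl2, −78 °C
Reagents that add atoms: 1,2-bis(trimethylsilyloxy)ethane C[Si](C)(C)OCCO[Si](C)(C)C
Why: Silyl-triflate-catalysed acetalisation masks the aldehyde at low temperature without moving the double bond, and the neopentyl-type ketone does not react.

Step 18
Reactants: 25 dioxolane; 7 alkenyl bromide
Product: 26 C8-alkenylated ketone (side chain at C8 on the face of C6, double-bond geometry of 7 kept)
Conditions: LiN(SiMe3)2, Pd2(dba)3 (cat.), P(t-Bu)3 (cat.), toluene, 25 °C; then AcOH, −78 °C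
Reagents that add atoms: none
Why: Palladium-catalysed α-alkenylation of the ketone enolate (only C8 carries α-hydrogens) proceeds with retention at the bromide, and the more acidic product stays as its enolate until the cold quench, where protonation from the face opposite the silyloxy-bearing C6 should set C8.

Step 19
Reactants: 26 alkenylated ketone
Product: 27 keto diol (free C6 tertiary and primary allylic hydroxyls)
Conditions: HF·pyridine, pyridine, THF, 0 to 25 °C
Reagents that add atoms: none
Why: Buffered fluoride cleaves both silyl ethers without enolising the β,γ-unsaturated ketone or opening the dioxolane.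

Step 20
Reactants: 27 keto diol
Product: 28 triol (C7 hydroxyl on the face of C2, trans to the C8 side chain)
Conditions: Me4NBH(OAc)3, MeCN/AcOH, −30 °C
Reagents that add atoms: none
Why: Evans–Saksena reduction: the tertiary C6 hydroxyl binds boron and delivers hydride to the ketone face on which C6 lies, which sets the C7 carbinol.

Step 21
Reactants: 28 triol
Product: 29 primary allylic acetate
Conditions: Ac2O, pyridine, CH2Cl2, −20 °C
Reagents that add atoms: acetic anhydride CC(=O)OC(C)=O
Why: Acetylation takes the primary allylic alcohol in preference to the neopentyl-type secondary and the tertiary hydroxyl.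

Step 22
Reactants: 29 acetate
Product: 30 target CNP0271899.1
Conditions: PPTS (cat.), acetone/H2O, 25 °C
Reagents that add atoms: water O
Why: Mild acid hydrolysis of the allylic dioxolane releases the enal without touching the esters or the triene.

Compound list
1 | (E)-pent-2-en-4-yn-1-ol | C#C/C=C/CO | starting material
2 | [(1E,3E)-5-(dimethylalumanyloxy)-2-methylpenta-1,3-dien-1-yl]dimethylalumane | C[Al](C)/C=C(C)/C=C/CO[Al](C)C | intermediate
3 | (2E,4E)-4,8-dimethylnona-2,4,7-trien-1-ol | OC/C=C/C(C)=C/CC=C(C)C | intermediate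
4 | (2E,4E)-4,8-dimethylnona-2,4,7-trienal | O=C/C=C/C(C)=C/CC=C(C)C | intermediate
5 | ethyl (2Z,4E,6E)-2-bromo-6,10-dimethylundeca-2,4,6,9-tetraenoate | CCOC(=O)/C(Br)=C/C=C/C(C)=C/CC=C(C)C | intermediate
6 | (2Z,4E,6E)-2-bromo-6,10-dimethylundeca-2,4,6,9-tetraen-1-ol | OC/C(Br)=C/C=C/C(C)=C/CC=C(C)C | intermediate
7 | tert-butyl{[(2Z,4E,6E)-2-bromo-6,10-dimethylundeca-2,4,6,9-tetraen-1-yl]oxy}dimethylsilane | CC(C)(C)[Si](C)(C)OC/C(Br)=C/C=C/C(C)=C/CC=C(C)C | intermediate
8 | (S)-carvone | CC1=CC[C@@H](CC1=O)C(C)=C | starting material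
9 | (5S,6R)-6-allyl-2-methyl-5-(prop-1-en-2-yl)cyclohex-2-en-1-one | C=CC[C@@H]1[C@@H](C(C)=C)CC=C(C)C1=O | intermediate
10 | lithium enolate of the 2,3-dihydro ketone | C=CC[C@@H]1[C@@H](C(C)=C)CCC(C)=C1[O-].[Li+] | intermediate
11 | (5S,6R)-6-allyl-2-methyl-5-(prop-1-en-2-yl)cyclohex-1-en-1-yl trifluoromethanesulfonate | C=CC[C@@H]1[C@@H](C(C)=C)CCC(C)=C1OS(=O)(=O)C(F)(F)F | intermediate
12 | [(5S,6R)-6-allyl-2-methyl-5-(prop-1-en-2-yl)cyclohex-1-en-1-yl]trimethylstannane | C=CC[C@@H]1[C@@H](C(C)=C)CCC(C)=C1[Sn](C)(C)C | intermediate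
13 | cyclobutanone | O=C1CCC1 | starting material
14 | alkenyllithium from 12 | C=CC[C@@H]1[C@@H](C(C)=C)CCC(C)=C1[Li] | intermediate
15 | 1-[(5S,6R)-6-allyl-2-methyl-5-(prop-1-en-2-yl)cyclohex-1-en-1-yl]cyclobutan-1-ol | C=CC[C@@H]1[C@@H](C(C)=C)CCC(C)=C1C2(O)CCC2 | intermediate
16 | pinacol boronate of the hydroborated allyl group | CC1(C)OB(CCC[C@@H]2[C@@H](C(C)=C)CCC(C)=C2C3(O)CCC3)OC1(C)C | intermediate
17 | 1-[(5S,6R)-6-(3-hydroxypropyl)-2-methyl-5-(prop-1-en-2-yl)cyclohex-1-en-1-yl]cyclobutan-1-ol | OCCC[C@@H]1[C@@H](C(C)=C)CCC(C)=C1C2(O)CCC2 | intermediate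
18 | 3-[(1R,6S)-2-(1-hydroxycyclobutyl)-3-methyl-6-(prop-1-en-2-yl)cyclohex-2-en-1-yl]propyl decanoate | CCCCCCCCCC(=O)OCCC[C@@H]1[C@@H](C(C)=C)CCC(C)=C1C2(O)CCC2 | intermediate
19 | epoxy alcohol (epoxide oxygen cis to the chain) | CCCCCCCCCC(=O)OCCC[C@@H]1[C@@H](C(C)=C)CC[C@]2(C)O[C@]12C3(O)CCC3 | intermediate
20 | spiro β-hydroxy ketone | CCCCCCCCCC(=O)OCCC[C@@H]1[C@@H](C(C)=C)CC[C@](C)(O)[C@@]12CCCC2=O | intermediate
21 | C6 triethylsilyl ether of 20 | CCCCCCCCCC(=O)OCCC[C@@H]1[C@@H](C(C)=C)CC[C@](C)(O[Si](CC)(CC)CC)[C@@]12CCCC2=O | intermediate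
22 | allylic alcohol from oxidation of the isopropenyl methyl group | CCCCCCCCCC(=O)OCCC[C@@H]1[C@@H](C(=C)CO)CC[C@](C)(O[Si](CC)(CC)CC)[C@@]12CCCC2=O | intermediate
23 | 2-substituted acrolein | CCCCCCCCCC(=O)OCCC[C@@H]1[C@@H](C(=C)C=O)CC[C@](C)(O[Si](CC)(CC)CC)[C@@]12CCCC2=O | intermediate
24 | (Z)-tetrasubstituted enal | CCCCCCCCCC(=O)OCCC[C@@H]1/C(=C(/C)C=O)CC[C@](C)(O[Si](CC)(CC)CC)[C@@]12CCCC2=O | intermediate
25 | 1,3-dioxolane of 24 | CCCCCCCCCC(=O)OCCC[C@@H]1/C(=C(/C)C2OCCO2)CC[C@](C)(O[Si](CC)(CC)CC)[C@@]13CCCC3=O | intermediate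
26 | C8-alkenylated ketone | CCCCCCCCCC(=O)OCCC[C@@H]1/C(=C(/C)C2OCCO2)CC[C@](C)(O[Si](CC)(CC)CC)[C@@]13CC[C@H](\C(=C/C=C/C(C)=C/CC=C(C)C)CO[Si](C)(C)C(C)(C)C)C3=O | intermediate
27 | keto diol | CCCCCCCCCC(=O)OCCC[C@@H]1/C(=C(/C)C2OCCO2)CC[C@](C)(O)[C@@]13CC[C@H](\C(=C/C=C/C(C)=C/CC=C(C)C)CO)C3=O | intermediate
28 | triol | CCCCCCCCCC(=O)OCCC[C@@H]1/C(=C(/C)C2OCCO2)CC[C@](C)(O)[C@@]13CC[C@H](\C(=C/C=C/C(C)=C/CC=C(C)C)CO)[C@H]3O | intermediate
29 | primary allylic acetate | CCCCCCCCCC(=O)OCCC[C@@H]1/C(=C(/C)C2OCCO2)CC[C@](C)(O)[C@@]13CC[C@H](\C(=C/C=C/C(C)=C/CC=C(C)C)COC(C)=O)[C@H]3O | intermediate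
30 | CNP0271899.1 | CCCCCCCCCC(=O)OCCC[C@@H]1/C(=C(/C)C=O)CC[C@](C)(O)[C@@]12CC[C@H](\C(=C/C=C/C(C)=C/CC=C(C)C)COC(C)=O)[C@H]2O | target

Total step count: 22. Longest linear sequence: 17 steps (steps 6 to 22, from (S)-carvone).

Steps most likely to fail

Step 16. The hydride catalyst walks the double bond into the tetrasubstituted position without any element that decides on which side of the new alkene the aldehyde ends up, so the wrong geometry may dominate, and decarbonylation may compete. The fallback lets a ring decide the geometry. It sets out from 23: Pinnick oxidation (NaClO2, NaH2PO4, 2-methyl-2-butene) should give the acrylic acid F1, and methanolysis of the decanoate (K2CO3, MeOH) the hydroxy acid F2. Yamaguchi lactonisation (2,4,6-trichlorobenzoyl chloride, Et3N, then DMAP, toluene, high dilution) should close the eight-membered α-methylene lactone F3, which is possible because the C2 chain and the C3 substituent are trans on neighbouring carbons. The same RuHCl(CO)(PPh3)3 isomerisation then has to give the endocyclic alkene, and in an eight-membered ring this can only be cis, that is with the carbonyl carbon syn to C2 (unsaturated lactone F4). Reduction with i-Bu2AlH should give the triol F5 (lactone and ketone both reduced; the C7 configuration is immaterial), MnO2 should oxidise only the allylic alcohol to the (Z)-enal F6, and decanoyl chloride with 2,4,6-collidine at −78 °C should acylate the primary alcohol to the hydroxy enal F7. Dess–Martin oxidation of the C7 alcohol brings the sequence back to 24.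

Step 18. The coupling joins a hindered enolate to a sensitive bromotriene under strong base; the β,γ-unsaturated ketone may slip into conjugation, the C8 configuration may erode on protonation, and the coupling itself may stall. The fallback forms the C8–alkenyl bond without an enolate coupling. It sets out from 25 and 7: dehydrogenation with 2-iodoxybenzoic acid (DMSO/toluene, 70 °C) should give the cyclopentenone F8, and I2 with pyridine the α-iodoenone F9. Bromide 7 is converted by t-BuLi and then Bu3SnCl into the alkenylstannane F10. Stille coupling (Pd2(dba)3, AsPh3, CuI, DMF, 25 °C) should give the 2-alkenyl enone F11. Conjugate reduction with [(Ph3P)CuH]6 and protonation of the resulting enolate from the face opposite C6 returns to 26.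

Step 12. Oxygen may be delivered to the face of the tetrasubstituted alkene opposite the C6 chain, because the directing hydroxyl sits on a carbon that is not itself a stereocentre and two ring substituents compete for control. The fallback replaces substrate control by reagent control: from 18, a chiral hafnium bishydroxamate catalyst (Hf(Ot-Bu)4 with a C2-symmetric bishydroxamic acid ligand) and cumene hydroperoxide, of the kind used for tertiary allylic alcohols, with the ligand enantiomer chosen to place oxygen cis to the chain, leads directly to 19 (F0).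

Further compounds
F1 | step 16 | acrylic acid from 23 | CCCCCCCCCC(=O)OCCC[C@@H]1[C@@H](C(=C)C(O)=O)CC[C@](C)(O[Si](CC)(CC)CC)[C@@]12CCCC2=O
F2 | step 16 | hydroxy acid | OCCC[C@@H]1[C@@H](C(=C)C(O)=O)CC[C@](C)(O[Si](CC)(CC)CC)[C@@]12CCCC2=O
F3 | step 16 | eight-membered α-methylene lactone | O=C1OCCC[C@@H]2[C@@H](C1=C)CC[C@](C)(O[Si](CC)(CC)CC)[C@@]23CCCC3=O
F4 | step 16 | eight-membered endocyclic unsaturated lactone | O=C1OCCC[C@@H]2/C(=C1/C)CC[C@](C)(O[Si](CC)(CC)CC)[C@@]23CCCC3=O
F5 | step 16 | triol | OCCC[C@@H]1/C(=C(/C)CO)CC[C@](C)(O[Si](CC)(CC)CC)[C@@]12CCC[C@@H]2O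
F6 | step 16 | (Z)-enal diol | OCCC[C@@H]1/C(=C(/C)C=O)CC[C@](C)(O[Si](CC)(CC)CC)[C@@]12CCC[C@@H]2O
F7 | step 16 | hydroxy enal decanoate | CCCCCCCCCC(=O)OCCC[C@@H]1/C(=C(/C)C=O)CC[C@](C)(O[Si](CC)(CC)CC)[C@@]12CCC[C@@H]2O
F8 | step 18 | cyclopentenone | CCCCCCCCCC(=O)OCCC[C@@H]1/C(=C(/C)C2OCCO2)CC[C@](C)(O[Si](CC)(CC)CC)[C@@]13CC=CC3=O
F9 | step 18 | α-iodoenone | CCCCCCCCCC(=O)OCCC[C@@H]1/C(=C(/C)C2OCCO2)CC[C@](C)(O[Si](CC)(CC)CC)[C@@]13CC=C(I)C3=O
F10 | step 18 | alkenylstannane from 7 | CC(C)(C)[Si](C)(C)OC/C(=C/C=C/C(C)=C/CC=C(C)C)[Sn](CCCC)(CCCC)CCCC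
F11 | step 18 | 2-alkenyl cyclopentenone | CCCCCCCCCC(=O)OCCC[C@@H]1/C(=C(/C)C2OCCO2)CC[C@](C)(O[Si](CC)(CC)CC)[C@@]13CC=C(\C(=C/C=C/C(C)=C/CC=C(C)C)CO[Si](C)(C)C(C)(C)C)C3=O
F0 | step 12 | none | none
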